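**Retrosynthetic overview**

1. The target is ring C (the central 1,2,4,5-tetramethoxybenzene) carrying indole A (unsubstituted indol-3-yl) and indole B (5-prenylindol-3-yl) on its two para carbons; the last step strips an N-silyl group from indole A and a C2-silyl group from indole B.
2. The strategy rests on indole B having a free C2–H, ring C on C3 and the prenyl group on C5 (para to N1): cutting N1–C2 and C3–C3a gives 2-iodo-4-prenylaniline 17 and ring C arylalkyne 13, whose two sp carbons become C2 (silyl end) and C3 (ring C end).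
3. Alkyne 13 comes from iodide 11 by Sonogashira coupling; 11 comes from lithiation of 9 at the one ring C C–H, which lies between two methoxy groups, while the N-triisopropylsilyl group shields indole C2.
4. The ring C–indole A bond comes from addition of lithiated 1 to the C3 ketone of isatin, followed by reductive aromatisation; aniline 17 comes from 4-iodoaniline by Stille prenylation and ortho-iodination.
5. Ring order: ring C and the indole A bicycle are bought (as 1 and isatin; the pyrrole of indole A is aromatised in step 2); the pyrrole ring of indole B is the only ring built, in step 8.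

Key step: step 8

Remark: tributyl(3-methylbut-2-en-1-yl)stannane is taken as a purchased reagent; the target has no stereocentre, and the only stereocentre on the way (the carbinol carbon of 5 and 6) is racemic and becomes sp2 in step 2.

**Route**

Step 1
Reactants: 1 1,2,4,5-tetramethoxybenzene; 2 isatin
Product: 5 rac-3-hydroxy-3-(2,3,5,6-tetramethoxyphenyl)indolin-2-one, via 2,3,5,6-tetramethoxyphenyllithium 3 (not isolated), via isatin sodium salt 4 (not isolated)
Conditions: 1, n-BuLi, THF, 0 °C; separately 2, NaH, THF, 0 °C; 3 added to 4, −78 °C to rt; H2O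
Reagents that add atoms: n-butyllithium, [Li]CCCC (supplies only the lithium of intermediate 3); sodium hydride, [Na+].[H-] (supplies only the sodium of intermediate 4)
Why: Directed ortho-lithiation of 1 at a C–H flanked by two methoxy groups gives 3, which undergoes 1,2-addition to the C3 ketone of N-deprotonated isatin (the C2 carbonyl is deactivated as the amidate); the carbinol centre forms as a racemate and is erased in step 2.

Step 2
Reactants: 5 rac-3-hydroxy-3-(2,3,5,6-tetramethoxyphenyl)indolin-2-one
Product: 7 3-(2,3,5,6-tetramethoxyphenyl)-1H-indole, via rac-3-(2,3,5,6-tetramethoxyphenyl)indolin-3-ol 6 (not isolated)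
Conditions: BH3·THF (4 equiv), THF, 0 °C to rt; then 1 M HCl aq, rt
Reagents that add atoms: none
Why: Borane reduction of the lactam to indoline 6 and acid-promoted dehydration of its benzylic tertiary alcohol (aromatisation) is the established conversion of 3-substituted 3-hydroxyoxindoles into 3-substituted indoles; the aryl methyl ethers are inert.

Step 3
Reactants: 7 3-(2,3,5,6-tetramethoxyphenyl)-1H-indole
Product: 9 3-(2,3,5,6-tetramethoxyphenyl)-1-(triisopropylsilyl)indole, via sodium 3-(2,3,5,6-tetramethoxyphenyl)indol-1-ide 8 (not isolated)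
Conditions: NaH, THF, 0 °C; TIPSCl, rt
Reagents that add atoms: chlorotriisopropylsilane, CC(C)[Si](Cl)(C(C)C)C(C)C; sodium hydride, [Na+].[H-] (supplies only the sodium of intermediate 8)
Why: N-silylation of the indolyl sodium salt; the bulky triisopropylsilyl group removes the acidic N–H and sterically blocks deprotonation at indole C2 in step 4.

Step 4
Reactants: 9 3-(2,3,5,6-tetramethoxyphenyl)-1-(triisopropylsilyl)indole
Product: 11 3-(4-iodo-2,3,5,6-tetramethoxyphenyl)-1-(triisopropylsilyl)indole, via 2,3,5,6-tetramethoxy-4-[1-(triisopropylsilyl)indol-3-yl]phenyllithium 10 (not isolated)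
Conditions: n-BuLi (1.2 equiv), TMEDA, THF, 0 °C; then I2, −78 °C to rt; Na2S2O3 aq
Reagents that add atoms: iodine, II; n-butyllithium, [Li]CCCC (supplies only the lithium of intermediate 10)
Why: Directed ortho-metalation at the only ring C C–H, doubly activated by its two flanking methoxy groups, followed by iodine quench of the aryllithium; N-triisopropylsilylindoles resist C2 lithiation because the silyl group shields that position.

Step 5
Reactants: 11 3-(4-iodo-2,3,5,6-tetramethoxyphenyl)-1-(triisopropylsilyl)indole; 12 ethynyltrimethylsilane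
Product: 13 3-{2,3,5,6-tetramethoxy-4-[(trimethylsilyl)ethynyl]phenyl}-1-(triisopropylsilyl)indole
Conditions: PdCl2(PPh3)2 (5 mol%), CuI (10 mol%), Et3N–THF, 60 °C, sealed tube
Reagents that add atoms: none
Why: Sonogashira coupling of an aryl iodide; the linear alkyne tolerates the two ortho methoxy groups, and both silyl groups are stable to amine base.

Step 6
Reactants: 14 4-iodoaniline; 15 tributyl(3-methylbut-2-en-1-yl)stannane
Product: 16 4-(3-methylbut-2-en-1-yl)aniline
Conditions: Pd(PPh3)4 (5 mol%), DMF, 100 °C
Reagents that add atoms: none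
Why: Migita–Kosugi–Stille coupling of an aryl iodide with an allylic stannane, expected to transfer the prenyl group mainly through its CH2 terminus to give the linear isomer; the free amine is tolerated.

Step 7
Reactants: 16 4-(3-methylbut-2-en-1-yl)aniline
Product: 17 2-iodo-4-(3-methylbut-2-en-1-yl)aniline
Conditions: NIS (1.0 equiv), MeCN, 0 °C, dark
Reagents that add atoms: N-iodosuccinimide, O=C1CCC(=O)N1I
Why: Electrophilic aromatic iodination of an aniline with a blocked para position goes ortho to the amino group; with one equivalent of reagent and no added nucleophile the strongly activated ring should outcompete the trisubstituted alkene.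

Step 8
Reactants: 13 3-{2,3,5,6-tetramethoxy-4-[(trimethylsilyl)ethynyl]phenyl}-1-(triisopropylsilyl)indole; 17 2-iodo-4-(3-methylbut-2-en-1-yl)aniline (1.5 equiv)
Product: 18 3-{2,3,5,6-tetramethoxy-4-[1-(triisopropylsilyl)indol-3-yl]phenyl}-5-(3-methylbut-2-en-1-yl)-2-(trimethylsilyl)-1H-indole
Conditions: Pd(OAc)2 (10 mol%), LiCl (1 equiv), K2CO3 (3 equiv), DMF, 100 °C
Reagents that add atoms: none
Why: Pd(OAc)2 is reduced in the flask to zerovalent palladium, which inserts into the C–I bond of 17; the resulting arylpalladium halide (divalent palladium) adds syn across the alkyne of 13 so that the aniline carbon bonds to the alkyne carbon bearing ring C (C3–C3a) and palladium sits on the silyl-bearing carbon. The amino group then displaces halide on palladium with loss of HX to carbonate, and C–N reductive elimination from the six-membered azapalladacycle forms N1–C2 and returns zerovalent palladium. This is the Larock heteroannulation of ortho-iodoanilines with internal aryl(silyl)alkynes, a known reaction type. The pyrrole ring of indole B is closed as a formal [3+2] annulation (N1–C7a–C3a from 17, C2–C3 from the alkyne), the ring-closing event being the intramolecular C–N reductive elimination; no stereocentre is formed. The step needs regioselective insertion (silicon at C2, ring C at C3), which the trimethylsilyl group secures because the bulkier, palladium-stabilising silyl terminus ends up next to the metal and hence next to nitrogen; it also needs chemoselectivity for C–I over the prenyl alkene, which the trisubstituted, non-activated alkene provides by being a poor partner for carbopalladation. Because the ring C–indole B bond comes from the alkyne carbon already attached to ring C, no cross-coupling at the doubly ortho-substituted ring C carbon is required, and the prenyl group para to nitrogen in 17 maps onto C5; any N-triisopropylsilyl group lost to carbonate here would converge in step 9.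

Step 9
Reactants: 18 3-{2,3,5,6-tetramethoxy-4-[1-(triisopropylsilyl)indol-3-yl]phenyl}-5-(3-methylbut-2-en-1-yl)-2-(trimethylsilyl)-1H-indole
Product: 20 3-[4-(1H-indol-3-yl)-2,3,5,6-tetramethoxyphenyl]-5-(3-methylbut-2-en-1-yl)-1H-indole (CNP0306547.0), via 3-[4-(1H-indol-3-yl)-2,3,5,6-tetramethoxyphenyl]-5-(3-methylbut-2-en-1-yl)-2-(trimethylsilyl)-1H-indole 19 (not isolated)
Conditions: TBAF (1 M in THF, wet, 5 equiv), THF, rt then 65 °C
Reagents that add atoms: none
Why: Fluoride cleaves the N–Si bond at room temperature and then, on heating, the C2–Si bond of the 2-silylindole (fluoride-induced protodesilylation with water as proton source); the non-acidic medium leaves the prenyl alkene untouched.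

**Compound list**

1 | 1,2,4,5-tetramethoxybenzene | COc1cc(OC)c(OC)cc1OC | starting material
2 | isatin | O=C1Nc2ccccc2C1=O | starting material
3 | 2,3,5,6-tetramethoxyphenyllithium | [Li]c1c(OC)c(OC)cc(OC)c1OC | intermediate
4 | isatin sodium salt | O=C1[N-]c2ccccc2C1=O.[Na+] | intermediate
5 | rac-3-hydroxy-3-(2,3,5,6-tetramethoxyphenyl)indolin-2-one | COc1cc(OC)c(OC)c(C2(O)C(=O)Nc3ccccc32)c1OC | intermediate
6 | rac-3-(2,3,5,6-tetramethoxyphenyl)indolin-3-ol | COc1cc(OC)c(OC)c(C2(O)CNc3ccccc32)c1OC | intermediate
7 | 3-(2,3,5,6-tetramethoxyphenyl)-1H-indole | COc1cc(OC)c(OC)c(-c2c[nH]c3ccccc23)c1OC | intermediate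
8 | sodium 3-(2,3,5,6-tetramethoxyphenyl)indol-1-ide | COc1cc(OC)c(OC)c(-c2c[n-]c3ccccc23)c1OC.[Na+] | intermediate
9 | 3-(2,3,5,6-tetramethoxyphenyl)-1-(triisopropylsilyl)indole | COc1cc(OC)c(OC)c(-c2cn([Si](C(C)C)(C(C)C)C(C)C)c3ccccc23)c1OC | intermediate
10 | 2,3,5,6-tetramethoxy-4-[1-(triisopropylsilyl)indol-3-yl]phenyllithium | [Li]c1c(OC)c(OC)c(-c2cn([Si](C(C)C)(C(C)C)C(C)C)c3ccccc23)c(OC)c1OC | intermediate
11 | 3-(4-iodo-2,3,5,6-tetramethoxyphenyl)-1-(triisopropylsilyl)indole | Ic1c(OC)c(OC)c(-c2cn([Si](C(C)C)(C(C)C)C(C)C)c3ccccc23)c(OC)c1OC | intermediate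
12 | ethynyltrimethylsilane | C#C[Si](C)(C)C | starting material
13 | 3-{2,3,5,6-tetramethoxy-4-[(trimethylsilyl)ethynyl]phenyl}-1-(triisopropylsilyl)indole | C[Si](C)(C)C#Cc1c(OC)c(OC)c(-c2cn([Si](C(C)C)(C(C)C)C(C)C)c3ccccc23)c(OC)c1OC | intermediate
14 | 4-iodoaniline | Nc1ccc(I)cc1 | starting material
15 | tributyl(3-methylbut-2-en-1-yl)stannane | CCCC[Sn](CCCC)(CCCC)CC=C(C)C | starting material
16 | 4-(3-methylbut-2-en-1-yl)aniline | Nc1ccc(CC=C(C)C)cc1 | intermediate
17 | 2-iodo-4-(3-methylbut-2-en-1-yl)aniline | Nc1ccc(CC=C(C)C)cc1I | intermediate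
18 | 3-{2,3,5,6-tetramethoxy-4-[1-(triisopropylsilyl)indol-3-yl]phenyl}-5-(3-methylbut-2-en-1-yl)-2-(trimethylsilyl)-1H-indole | C[Si](C)(C)c1[nH]c2ccc(CC=C(C)C)cc2c1-c1c(OC)c(OC)c(-c2cn([Si](C(C)C)(C(C)C)C(C)C)c3ccccc23)c(OC)c1OC | intermediate
19 | 3-[4-(1H-indol-3-yl)-2,3,5,6-tetramethoxyphenyl]-5-(3-methylbut-2-en-1-yl)-2-(trimethylsilyl)-1H-indole | C[Si](C)(C)c1[nH]c2ccc(CC=C(C)C)cc2c1-c1c(OC)c(OC)c(-c2c[nH]c3ccccc23)c(OC)c1OC | intermediate
20 | 3-[4-(1H-indol-3-yl)-2,3,5,6-tetramethoxyphenyl]-5-(3-methylbut-2-en-1-yl)-1H-indole | COc1c(OC)c(-c2c[nH]c3ccc(CC=C(C)C)cc23)c(OC)c(OC)c1-c1c[nH]c2ccccc12 | target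

**Step count**

Total step count: 9.
Longest linear sequence: 7 steps (steps 1, 2, 3, 4, 5, 8, 9); steps 6 and 7 form the two-step aniline branch.

**Steps most likely to fail**

1. Step 8 (heteroannulation). The alkyne carbon that must bond to the aniline ring is shielded by two ortho methoxy groups of ring C. Insertion may therefore be slow, and reduction or self-coupling of the iodoaniline, loss of the alkynyl silyl group to carbonate, or insertion with the reverse orientation could take over. Fallback: build indole B by the isatin chemistry of steps 1 and 2, setting out from isatin 2 and from 9. Isatin 2 is brominated para to nitrogen (NBS, MeCN) to 5-bromoisatin F1, which NaH converts into its sodium salt F2. Compound 9 is lithiated to 10 as in step 4, and 10 is added to F2 at −78 °C to give rac-5-bromo-3-hydroxy-3-{2,3,5,6-tetramethoxy-4-[1-(triisopropylsilyl)indol-3-yl]phenyl}indolin-2-one F3. BH3·THF reduction gives rac-5-bromo-3-{2,3,5,6-tetramethoxy-4-[1-(triisopropylsilyl)indol-3-yl]phenyl}indolin-3-ol F4, which dehydrates on mild acidic work-up to 5-bromo-3-{2,3,5,6-tetramethoxy-4-[1-(triisopropylsilyl)indol-3-yl]phenyl}-1H-indole F5. Stille coupling of the unhindered C5 bromide with 15 (Pd(PPh3)4, DMF, 100 °C) gives 3-{2,3,5,6-tetramethoxy-4-[1-(triisopropylsilyl)indol-3-yl]phenyl}-5-(3-methylbut-2-en-1-yl)-1H-indole F6. TBAF then removes the N-silyl group, and the fallback comes back to the route at target 20.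

2. Step 7 (iodination of the prenylaniline). The electrophilic iodine source may add to the trisubstituted prenyl alkene, or iodinate both ortho positions, instead of giving clean mono ortho-iodination. Fallback: place the ortho halogen before the alkene arrives, setting out from 4-iodoaniline 14. Bromination (NBS, MeCN, 0 °C) gives 2-bromo-4-iodoaniline F7. Stille coupling with 15, chemoselective for the C–I bond (Pd(PPh3)4, DMF, 80 °C), gives 2-bromo-4-(3-methylbut-2-en-1-yl)aniline F8. F8 is annulated with 13 under conditions suited to ortho-bromoanilines (Pd[P(t-Bu)3]2, Cy2NMe, 1,4-dioxane, 80 °C), and the fallback comes back to the route at 18.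

3. Step 4 (lithiation and iodination of ring C). Deprotonation may be incomplete, or may compete at indole C2, and the organolithium may attack the N–Si bond. Fallback: carry the ring C halogen in from the start, setting out from 1. Double bromination (Br2, CH2Cl2–AcOH, 0 °C) gives 1,4-dibromo-2,3,5,6-tetramethoxybenzene F9. Single bromine–lithium exchange (n-BuLi, 1.0 equiv, THF, −78 °C) gives 4-bromo-2,3,5,6-tetramethoxyphenyllithium F10, which is added to isatin sodium salt 4 to give rac-3-(4-bromo-2,3,5,6-tetramethoxyphenyl)-3-hydroxyindolin-2-one F11. BH3·THF reduction gives rac-3-(4-bromo-2,3,5,6-tetramethoxyphenyl)indolin-3-ol F12, which dehydrates on acidic work-up to 3-(4-bromo-2,3,5,6-tetramethoxyphenyl)-1H-indole F13. Sonogashira coupling with 12 under conditions for electron-rich aryl bromides (PdCl2(PhCN)2, P(t-Bu)3, CuI, i-Pr2NH, 1,4-dioxane, 50 °C) gives 3-{2,3,5,6-tetramethoxy-4-[(trimethylsilyl)ethynyl]phenyl}-1H-indole F14. No N-silyl group is needed because no lithiation follows. Annulation of F14 with 17 under the step 8 conditions brings the fallback back to the route at 19, which the heating stage of step 9 converts into 20.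

**Further compounds**

F1 | step 8 | 5-bromoisatin | O=C1Nc2ccc(Br)cc2C1=O
F2 | step 8 | 5-bromoisatin sodium salt | O=C1[N-]c2ccc(Br)cc2C1=O.[Na+]
F3 | step 8 | rac-5-bromo-3-hydroxy-3-{2,3,5,6-tetramethoxy-4-[1-(triisopropylsilyl)indol-3-yl]phenyl}indolin-2-one | COc1c(OC)c(C2(O)C(=O)Nc3ccc(Br)cc32)c(OC)c(OC)c1-c1cn([Si](C(C)C)(C(C)C)C(C)C)c2ccccc12
F4 | step 8 | rac-5-bromo-3-{2,3,5,6-tetramethoxy-4-[1-(triisopropylsilyl)indol-3-yl]phenyl}indolin-3-ol | COc1c(OC)c(C2(O)CNc3ccc(Br)cc32)c(OC)c(OC)c1-c1cn([Si](C(C)C)(C(C)C)C(C)C)c2ccccc12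
F5 | step 8 | 5-bromo-3-{2,3,5,6-tetramethoxy-4-[1-(triisopropylsilyl)indol-3-yl]phenyl}-1H-indole | COc1c(OC)c(-c2c[nH]c3ccc(Br)cc23)c(OC)c(OC)c1-c1cn([Si](C(C)C)(C(C)C)C(C)C)c2ccccc12
F6 | step 8 | 3-{2,3,5,6-tetramethoxy-4-[1-(triisopropylsilyl)indol-3-yl]phenyl}-5-(3-methylbut-2-en-1-yl)-1H-indole | COc1c(OC)c(-c2c[nH]c3ccc(CC=C(C)C)cc23)c(OC)c(OC)c1-c1cn([Si](C(C)C)(C(C)C)C(C)C)c2ccccc12
F7 | step 7 | 2-bromo-4-iodoaniline | Nc1ccc(I)cc1Br
F8 | step 7 | 2-bromo-4-(3-methylbut-2-en-1-yl)aniline | Nc1ccc(CC=C(C)C)cc1Br
F9 | step 4 | 1,4-dibromo-2,3,5,6-tetramethoxybenzene | COc1c(Br)c(OC)c(OC)c(Br)c1OC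
F10 | step 4 | 4-bromo-2,3,5,6-tetramethoxyphenyllithium | [Li]c1c(OC)c(OC)c(Br)c(OC)c1OC
F11 | step 4 | rac-3-(4-bromo-2,3,5,6-tetramethoxyphenyl)-3-hydroxyindolin-2-one | COc1c(Br)c(OC)c(OC)c(C2(O)C(=O)Nc3ccccc32)c1OC
F12 | step 4 | rac-3-(4-bromo-2,3,5,6-tetramethoxyphenyl)indolin-3-ol | COc1c(Br)c(OC)c(OC)c(C2(O)CNc3ccccc32)c1OC
F13 | step 4 | 3-(4-bromo-2,3,5,6-tetramethoxyphenyl)-1H-indole | COc1c(Br)c(OC)c(OC)c(-c2c[nH]c3ccccc23)c1OC
F14 | step 4 | 3-{2,3,5,6-tetramethoxy-4-[(trimethylsilyl)ethynyl]phenyl}-1H-indole | C[Si](C)(C)C#Cc1c(OC)c(OC)c(-c2c[nH]c3ccccc23)c(OC)c1OC
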